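**Strategy.** Ring B, the 2,4-dihydroxyphenyl ketone, is assembled last from open-chain parts. Its C2–C3–C4–C5 segment, oxygenated at C2 and C4, maps onto the bis-silyl dienol ether of methyl acetoacetate. Its C1–C6 edge maps onto the triple bond of a terminal ynone. One polarised Diels–Alder reaction forms C1–C2 and C5–C6, and loss of methanol gives the resorcinol with the acyl group already in place. The dienophile is a 1-arylbut-3-yn-2-one carrying the finished ring A (2-methoxy, 3-prenyl, 4,6-dioxygenated). Its two phenols are masked as triisopropylsilyl ethers, so the endgame needs fluoride and no acid.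

Key step: step 11

**Protecting-group design.**
- In the free target, the ring A C6–OH can form a five-membered hemiketal with the ketone, and acid dehydrates this irreversibly to the 2-arylbenzofuran.
- The ring A C4–OH sits next to the prenyl group, which acid closes to a 2,2-dimethylchroman.
- Acetal groups of the MOM type come off only with acid, so they are unsuitable for the last step. Silyl ethers are used on ring A instead.
- iPr3Si is preferred to tBuMe2Si. It must survive carbonate, an ylide, dilute aqueous acid and a neighbouring magnesium alkoxide, yet still falls to buffered fluoride at 0 °C.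

**Atom map of the key step.**

| Source atom | Ring B position |
|---|---|
| diene CH2 | C5 |
| diene C–OSi | C4 |
| diene CH | C3 |
| ketene acetal carbon | C2 |
| alkyne CH | C6 |
| acyl-bearing alkyne carbon | C1 |

**Assumption.** The target has no stereocentre. Transient stereocentres are formed racemic and are erased later, and enol ethers and the diene are used as mixtures of geometric isomers.

**Step 1**
Reactants: 1 2,4,6-trihydroxybenzaldehyde
Product: 2 2-hydroxy-4,6-bis(triisopropylsilyloxy)benzaldehyde
Conditions: iPr3SiCl (2.1 equiv), imidazole, DMF, 0 → 25 °C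
Reagents that add atoms: triisopropylsilyl chloride, CC(C)[Si](Cl)(C(C)C)C(C)C
Why: O-silylation takes the acidic 4-OH and one of the two equivalent ortho OH groups, while the last OH is hydrogen-bonded to the formyl oxygen and shielded from the bulky chloride, so two equivalents should stop at the bis-ether.

**Step 2**
Reactants: 3 2-methylbut-3-en-2-ol
Product: 4 tert-butyl 2-methylbut-3-en-2-yl carbonate
Conditions: n-BuLi, THF, −78 → 0 °C; Boc2O, 0 → 25 °C
Reagents that add atoms: di-tert-butyl dicarbonate, CC(C)(C)OC(=O)OC(=O)OC(C)(C)C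
Why: Alkoxycarbonylation of the deprotonated tertiary allylic alcohol is the standard activation, since the alcohol cannot alkylate a phenol directly but its carbonate ionises readily to a π-allyl complex.

**Step 3**
Reactants: 2 2-hydroxy-4,6-bis(triisopropylsilyloxy)benzaldehyde, 4 tert-butyl 2-methylbut-3-en-2-yl carbonate
Product: 5 2-[(2-methylbut-3-en-2-yl)oxy]-4,6-bis(triisopropylsilyloxy)benzaldehyde
Conditions: Pd(PPh3)4 (5 mol %), THF, 0 °C
Reagents that add atoms: none
Why: In this Tsuji–Trost O-allylation, zerovalent palladium ionises 4 with loss of CO2, the released tert-butoxide deprotonates 2, and at low temperature the phenoxide attacks the more substituted terminus of the 1,1-dimethyl-π-allyl complex to give the tertiary ether as the kinetic product.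

**Step 4**
Reactants: 5 2-[(2-methylbut-3-en-2-yl)oxy]-4,6-bis(triisopropylsilyloxy)benzaldehyde
Product: 7 2-hydroxy-3-(3-methylbut-2-en-1-yl)-4,6-bis(triisopropylsilyloxy)benzaldehyde, via Claisen dienone 6 (not isolated)
Conditions: o-xylene, 140 °C
Reagents that add atoms: none
Why: In this aromatic Claisen rearrangement the [3,3] shift ends productively only at C3, the sole unsubstituted ortho position, inverts the allyl unit so that its CH2 end bonds to the ring as a normal prenyl group, and becomes irreversible when 6 enolises to the chelated phenol.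

**Step 5**
Reactants: 7 2-hydroxy-3-(3-methylbut-2-en-1-yl)-4,6-bis(triisopropylsilyloxy)benzaldehyde
Product: 8 2-methoxy-3-(3-methylbut-2-en-1-yl)-4,6-bis(triisopropylsilyloxy)benzaldehyde
Conditions: MeI, K2CO3, acetone, 50 °C
Reagents that add atoms: iodomethane, CI
Why: In this Williamson ether synthesis the only free phenol is methylated, and the bulky aryl iPr3Si ethers tolerate anhydrous carbonate and are too hindered for silyl transfer to the phenoxide.

**Step 6**
Reactants: 8 2-methoxy-3-(3-methylbut-2-en-1-yl)-4,6-bis(triisopropylsilyloxy)benzaldehyde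
Product: 10 [2-methoxy-3-(3-methylbut-2-en-1-yl)-4,6-bis(triisopropylsilyloxy)phenyl]acetaldehyde, via methyl enol ether 9 (not isolated)
Conditions: Ph3PCH2OMe Cl, KOtBu, THF, 0 → 25 °C; then 2 M aq HCl, 25 °C
Reagents that add atoms: (methoxymethyl)triphenylphosphonium chloride, COC[P+](c1ccccc1)(c1ccccc1)c1ccccc1.[Cl-]; water, O
Why: Wittig methoxymethylenation followed by acid hydrolysis of the enol ether is the standard one-carbon homologation of an aryl aldehyde, and dilute acid at room temperature spares the aryl iPr3Si ethers and a prenyl group that has no free phenol beside it.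

**Step 7**
Reactants: 10 [2-methoxy-3-(3-methylbut-2-en-1-yl)-4,6-bis(triisopropylsilyloxy)phenyl]acetaldehyde, 11 ethynylmagnesium bromide
Product: 12 1-[2-methoxy-3-(3-methylbut-2-en-1-yl)-4,6-bis(triisopropylsilyloxy)phenyl]but-3-yn-2-ol (racemic)
Conditions: HC≡CMgBr, THF, −78 → −20 °C; H2O quench
Reagents that add atoms: none
Why: In this Grignard 1,2-addition the weakly basic acetylide adds to the arylacetaldehyde faster than it enolises it, the carbinol centre forms racemic and is removed in step 8, and the low temperature, the magnesium counter-ion and the bulk of iPr3Si suppress silyl migration from the C6 oxygen to the alkoxide.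

**Step 8**
Reactants: 12 1-[2-methoxy-3-(3-methylbut-2-en-1-yl)-4,6-bis(triisopropylsilyloxy)phenyl]but-3-yn-2-ol
Product: 13 1-[2-methoxy-3-(3-methylbut-2-en-1-yl)-4,6-bis(triisopropylsilyloxy)phenyl]but-3-yn-2-one
Conditions: Dess–Martin periodinane, NaHCO3, CH2Cl2, 0 °C
Reagents that add atoms: none
Why: Buffered Dess–Martin oxidation converts a secondary propargylic alcohol into the ynone under near-neutral conditions, which avoids enolisation at the acidic ArCH2 position and conjugate addition to the terminal ynone, which is used at once.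

**Step 9**
Reactants: 14 methyl acetoacetate
Product: 15 methyl 3-(trimethylsilyloxy)but-2-enoate (E/Z mixture)
Conditions: Me3SiCl, Et3N, hexane, 25 °C
Reagents that add atoms: chlorotrimethylsilane, C[Si](C)(C)Cl
Why: O-silylation of the readily enolised β-keto ester with an amine base gives the silyl enol ether and masks the acidic α-position for the next deprotonation.

**Step 10**
Reactants: 15 methyl 3-(trimethylsilyloxy)but-2-enoate
Product: 16 1-methoxy-1,3-bis(trimethylsilyloxy)buta-1,3-diene (mixture of geometric isomers)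
Conditions: LiN(iPr)2, THF, −78 °C; Me3SiCl, −78 → 0 °C; non-aqueous work-up
Reagents that add atoms: chlorotrimethylsilane, C[Si](C)(C)Cl
Why: Kinetic γ-deprotonation of the vinylogous ester at its methyl group followed by O-silylation of the dienolate is the established preparation of this silyl ketene acetal diene.

**Step 11**
Reactants: 13 1-[2-methoxy-3-(3-methylbut-2-en-1-yl)-4,6-bis(triisopropylsilyloxy)phenyl]but-3-yn-2-one, 16 1-methoxy-1,3-bis(trimethylsilyloxy)buta-1,3-diene
Product: 19 1-(2,4-dihydroxyphenyl)-2-[2-methoxy-3-(3-methylbut-2-en-1-yl)-4,6-bis(triisopropylsilyloxy)phenyl]ethan-1-one, via cycloadduct 17 (not isolated), via bis(trimethylsilyl) ether 18 (not isolated)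
Conditions: 16 (2.5 equiv), toluene, 25 → 80 °C; then 0.5 M aq HCl, THF, 0 °C, 15 min
Reagents that add atoms: none
Why: Three oxygen donors place the largest HOMO coefficient of 16 on its CH2 terminus and the LUMO of 13 is largest at the unsubstituted alkyne carbon, so these atoms bond first (C5–C6) and the ketene acetal carbon closes onto the acyl-bearing alkyne carbon (C1–C2) in a concerted but strongly asynchronous normal-electron-demand [4+2] cycloaddition. Ring B is thus closed as a six-membered ring in one intermolecular cycloaddition, first as the 1,4-cyclohexadiene 17, whose mixed ketal carbon expels methanol together with a C5 proton to give arene 18, and brief dilute acid then hydrolyses the labile Me3Si ethers but not the iPr3Si ethers. The closest known reaction type is the Diels–Alder/aromatisation of 1-alkoxy-1,3-bis(silyloxy)butadienes with acetylenic ketones and esters, which gives 2,4-dihydroxyaryl carbonyl compounds. No stereocentre is set, because the one at the ketal carbon of 17 disappears on aromatisation. The selectivity needed is regiochemical (oxygen at C2 and C4 instead of C3 and C5), and it is secured by the match between the nucleophilic CH2 terminus and the sterically open, electrophilic β-carbon of the terminal ynone. Running the reaction without a Lewis acid leaves the ketone carbonyl unactivated towards attack by the central diene carbon, ring A offers no OH to protonate the ketene acetal, and the electron-rich prenyl alkene cannot compete as a dienophile.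

**Step 12**
Reactants: 19 1-(2,4-dihydroxyphenyl)-2-[2-methoxy-3-(3-methylbut-2-en-1-yl)-4,6-bis(triisopropylsilyloxy)phenyl]ethan-1-one
Product: 20 glicophenone
Conditions: Bu4NF (2.5 equiv), AcOH (2.5 equiv), THF, 0 °C, argon; pH 7 buffer work-up
Reagents that add atoms: none
Why: Fluoride-induced desilylation of aryl silyl ethers is fast at 0 °C, and the acetic acid buffer keeps the medium near neutral, so the acid-driven closures to the benzofuran and the chroman and the air oxidation of phenoxides should all be avoided.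

**Compound list**
1 | 2,4,6-trihydroxybenzaldehyde | O=Cc1c(O)cc(O)cc1O | starting material
2 | 2-hydroxy-4,6-bis(triisopropylsilyloxy)benzaldehyde | O=Cc1c(O)cc(O[Si](C(C)C)(C(C)C)C(C)C)cc1O[Si](C(C)C)(C(C)C)C(C)C | intermediate
3 | 2-methylbut-3-en-2-ol | CC(C)(O)C=C | starting material
4 | tert-butyl 2-methylbut-3-en-2-yl carbonate | CC(C)(C)OC(=O)OC(C)(C)C=C | intermediate
5 | 2-[(2-methylbut-3-en-2-yl)oxy]-4,6-bis(triisopropylsilyloxy)benzaldehyde | O=Cc1c(OC(C)(C)C=C)cc(O[Si](C(C)C)(C(C)C)C(C)C)cc1O[Si](C(C)C)(C(C)C)C(C)C | intermediate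
6 | 5-(3-methylbut-2-en-1-yl)-6-oxo-2,4-bis(triisopropylsilyloxy)cyclohexa-1,3-diene-1-carbaldehyde (Claisen dienone, racemic, not isolated) | O=CC1=C(O[Si](C(C)C)(C(C)C)C(C)C)C=C(O[Si](C(C)C)(C(C)C)C(C)C)C(CC=C(C)C)C1=O | intermediate
7 | 2-hydroxy-3-(3-methylbut-2-en-1-yl)-4,6-bis(triisopropylsilyloxy)benzaldehyde | O=Cc1c(O)c(CC=C(C)C)c(O[Si](C(C)C)(C(C)C)C(C)C)cc1O[Si](C(C)C)(C(C)C)C(C)C | intermediate
8 | 2-methoxy-3-(3-methylbut-2-en-1-yl)-4,6-bis(triisopropylsilyloxy)benzaldehyde | COc1c(CC=C(C)C)c(O[Si](C(C)C)(C(C)C)C(C)C)cc(O[Si](C(C)C)(C(C)C)C(C)C)c1C=O | intermediate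
9 | 2-methoxy-1-(2-methoxyethenyl)-3-(3-methylbut-2-en-1-yl)-4,6-bis(triisopropylsilyloxy)benzene (E/Z mixture, not isolated) | COC=Cc1c(OC)c(CC=C(C)C)c(O[Si](C(C)C)(C(C)C)C(C)C)cc1O[Si](C(C)C)(C(C)C)C(C)C | intermediate
10 | [2-methoxy-3-(3-methylbut-2-en-1-yl)-4,6-bis(triisopropylsilyloxy)phenyl]acetaldehyde | COc1c(CC=C(C)C)c(O[Si](C(C)C)(C(C)C)C(C)C)cc(O[Si](C(C)C)(C(C)C)C(C)C)c1CC=O | intermediate
11 | ethynylmagnesium bromide | C#C[Mg]Br | starting material
12 | 1-[2-methoxy-3-(3-methylbut-2-en-1-yl)-4,6-bis(triisopropylsilyloxy)phenyl]but-3-yn-2-ol (racemic) | COc1c(CC=C(C)C)c(O[Si](C(C)C)(C(C)C)C(C)C)cc(O[Si](C(C)C)(C(C)C)C(C)C)c1CC(O)C#C | intermediate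
13 | 1-[2-methoxy-3-(3-methylbut-2-en-1-yl)-4,6-bis(triisopropylsilyloxy)phenyl]but-3-yn-2-one | COc1c(CC=C(C)C)c(O[Si](C(C)C)(C(C)C)C(C)C)cc(O[Si](C(C)C)(C(C)C)C(C)C)c1CC(=O)C#C | intermediate
14 | methyl acetoacetate | COC(=O)CC(C)=O | starting material
15 | methyl 3-(trimethylsilyloxy)but-2-enoate (E/Z mixture) | COC(=O)C=C(C)O[Si](C)(C)C | intermediate
16 | 1-methoxy-1,3-bis(trimethylsilyloxy)buta-1,3-diene (mixture of geometric isomers) | COC(O[Si](C)(C)C)=CC(=C)O[Si](C)(C)C | intermediate
17 | 1-[6-methoxy-4,6-bis(trimethylsilyloxy)cyclohexa-1,4-dien-1-yl]-2-[2-methoxy-3-(3-methylbut-2-en-1-yl)-4,6-bis(triisopropylsilyloxy)phenyl]ethan-1-one (racemic, not isolated) | COC1(O[Si](C)(C)C)C=C(O[Si](C)(C)C)CC=C1C(=O)Cc1c(OC)c(CC=C(C)C)c(O[Si](C(C)C)(C(C)C)C(C)C)cc1O[Si](C(C)C)(C(C)C)C(C)C | intermediate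
18 | 1-[2,4-bis(trimethylsilyloxy)phenyl]-2-[2-methoxy-3-(3-methylbut-2-en-1-yl)-4,6-bis(triisopropylsilyloxy)phenyl]ethan-1-one (not isolated) | COc1c(CC=C(C)C)c(O[Si](C(C)C)(C(C)C)C(C)C)cc(O[Si](C(C)C)(C(C)C)C(C)C)c1CC(=O)c1ccc(O[Si](C)(C)C)cc1O[Si](C)(C)C | intermediate
19 | 1-(2,4-dihydroxyphenyl)-2-[2-methoxy-3-(3-methylbut-2-en-1-yl)-4,6-bis(triisopropylsilyloxy)phenyl]ethan-1-one | COc1c(CC=C(C)C)c(O[Si](C(C)C)(C(C)C)C(C)C)cc(O[Si](C(C)C)(C(C)C)C(C)C)c1CC(=O)c1ccc(O)cc1O | intermediate
20 | glicophenone, 1-(2,4-dihydroxyphenyl)-2-[4,6-dihydroxy-2-methoxy-3-(3-methylbut-2-en-1-yl)phenyl]ethan-1-one | COc1c(CC=C(C)C)c(O)cc(O)c1CC(=O)c1ccc(O)cc1O | target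

**Total step count:** 12.
**Longest linear sequence:** 9 steps (1, 3, 4, 5, 6, 7, 8, 11, 12).

**Steps most likely to fail**

**Step 11.**
- What may go wrong: the diene terminus may add in conjugate fashion without ring closure at the ketene acetal carbon. The central diene carbon may instead close onto the ketone. The acidic ArCH2 group may protonate the ketene acetal. The terminal ynone may oligomerise on heating.
- Fallback: ring B is brought in as a ready-made arene by carbonyl addition. It sets out from 10 and comes back at 19.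
- 4-Bromoresorcinol is bis-allylated (allyl bromide, K2CO3, acetone) to 2,4-bis(allyloxy)-1-bromobenzene F1.
- Bromine–lithium exchange (n-BuLi, THF, −78 °C) gives 2,4-bis(allyloxy)phenyllithium F2.
- F2 adds to 10 to give racemic 1-[2,4-bis(allyloxy)phenyl]-2-[2-methoxy-3-(3-methylbut-2-en-1-yl)-4,6-bis(triisopropylsilyloxy)phenyl]ethan-1-ol F3.
- Dess–Martin oxidation gives the corresponding ethan-1-one F4.
- Neutral deallylation with Pd(PPh3)4 and morpholine (THF, 25 °C) leaves the prenyl group and the silyl ethers untouched and delivers 19.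

**Step 3.**
- What may go wrong: the phenoxide may attack the unsubstituted allyl terminus. The tertiary ether, whose aryloxide is a good leaving group, may also re-ionise and drift to the linear prenyl ether, which would place the wrong allyl isomer on the ring in step 4.
- Fallback: the tertiary C–O bond is made by propargylic substitution and the alkene by reduction. It sets out from 2 and comes back at 5.
- Copper-catalysed O-alkylation with 3-chloro-3-methylbut-1-yne (CuCl2 cat., DBU, MeCN, 0 °C) gives 2-[(2-methylbut-3-yn-2-yl)oxy]-4,6-bis(triisopropylsilyloxy)benzaldehyde F5.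
- Semi-hydrogenation (H2, Pd/CaCO3 poisoned with Pb(OAc)2, quinoline, EtOAc) gives 5.

**Step 6.**
- What may go wrong: olefination of the doubly ortho-substituted aldehyde may be sluggish. Hydrolysis of the enol ether may be slow and call for acid strong enough to attack the prenyl alkene or the silyl ethers. The arylacetaldehyde may self-condense in acid.
- Fallback: homologation through an epoxide. It sets out from 8 and comes back at 10.
- Corey–Chaykovsky methylenation (Me3SI, NaH, DMSO/THF, 0 °C) gives 2-[2-methoxy-3-(3-methylbut-2-en-1-yl)-4,6-bis(triisopropylsilyloxy)phenyl]oxirane F6.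
- The strongly stabilised benzylic position of F6 should allow a Meinwald rearrangement with catalytic InCl3 (THF, 25 °C), which gives 10 by a 1,2-hydride shift.

**Further compounds**
F1 | step 11 | 2,4-bis(allyloxy)-1-bromobenzene | C=CCOc1ccc(Br)c(OCC=C)c1
F2 | step 11 | 2,4-bis(allyloxy)phenyllithium | [Li]c1ccc(OCC=C)cc1OCC=C
F3 | step 11 | 1-[2,4-bis(allyloxy)phenyl]-2-[2-methoxy-3-(3-methylbut-2-en-1-yl)-4,6-bis(triisopropylsilyloxy)phenyl]ethan-1-ol (racemic) | COc1c(CC=C(C)C)c(O[Si](C(C)C)(C(C)C)C(C)C)cc(O[Si](C(C)C)(C(C)C)C(C)C)c1CC(O)c1ccc(OCC=C)cc1OCC=C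
F4 | step 11 | 1-[2,4-bis(allyloxy)phenyl]-2-[2-methoxy-3-(3-methylbut-2-en-1-yl)-4,6-bis(triisopropylsilyloxy)phenyl]ethan-1-one | COc1c(CC=C(C)C)c(O[Si](C(C)C)(C(C)C)C(C)C)cc(O[Si](C(C)C)(C(C)C)C(C)C)c1CC(=O)c1ccc(OCC=C)cc1OCC=C
F5 | step 3 | 2-[(2-methylbut-3-yn-2-yl)oxy]-4,6-bis(triisopropylsilyloxy)benzaldehyde | O=Cc1c(OC(C)(C)C#C)cc(O[Si](C(C)C)(C(C)C)C(C)C)cc1O[Si](C(C)C)(C(C)C)C(C)C
F6 | step 6 | 2-[2-methoxy-3-(3-methylbut-2-en-1-yl)-4,6-bis(triisopropylsilyloxy)phenyl]oxirane (racemic) | COc1c(CC=C(C)C)c(O[Si](C(C)C)(C(C)C)C(C)C)cc(O[Si](C(C)C)(C(C)C)C(C)C)c1C1CO1
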